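**Strategy**

Everything rests on cutting the C8–CH2 bond between ring A and ring E. Ring A is a phloroglucinol with a single free carbon, C8, lying between O1 and the C7 hydroxyl. The methylene on C8 is ortho to the ring E hydroxyl, so it can be brought in as the methylidene terminus of an ortho-quinone methide generated on ring E. One ZnCl2-promoted Friedel–Crafts hydroxybenzylation therefore joins (S)-6-(2-hydroxybenzyl)pinocembrin, which brings C2 from the chiral pool, to the E–F–G trimer salicyl alcohol whose ring F and ring G phenols are masked as acetates. The trimer comes from two aryllithium–aldehyde additions and one hydrogenolysis; acid methanolysis finishes the synthesis.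

Key step: step 8

Assumption: commercial (S)-pinocembrin of high enantiomeric purity is the only source of chirality, and compounds 5, 7 and 10 are bought as catalogue chemicals.

Remark on the structure: C2 is S and is the only stereocentre. Rings E and F each carry one methylene ortho and one para to their hydroxyl, rings D and G one ortho methylene only. The building blocks below reproduce this pattern.

**Route**

Step 1
Reactants: 1 (S)-pinocembrin; 2 2-hydroxybenzyl alcohol
Product: 4 (S)-6-(2-hydroxybenzyl)pinocembrin, via ortho-quinone methide 3 (not isolated)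
Conditions: ZnCl2 (anhydrous, 3 equiv), 1,4-dioxane, 70 °C, slow addition of 2 (0.8 equiv); chromatography, recovery of 1
Reagents that add atoms: none
Why: ZnCl2-promoted Friedel–Crafts hydroxybenzylation in which 2 loses water to the ortho-quinone methide 3 and ring A captures it at C6 or C8, so the C6 isomer 4 must be separated from the C8 isomer and the bis-adduct, while C2 is untouched because no base is present.

Step 2
Reactants: 5 5-bromo-2-hydroxybenzyl alcohol
Product: 6 6-bromo-2,2-dimethyl-4H-1,3-benzodioxine
Conditions: Me2C(OMe)2, p-TsOH·H2O (cat.), acetone, rt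
Reagents that add atoms: 2,2-dimethoxypropane, COC(C)(C)OC
Why: Acid-catalysed transketalisation ties the phenol and the benzylic alcohol into a cyclic ketal that tolerates organolithium reagents, base and neutral hydrogenolysis.

Step 3
Reactants: 6 6-bromo-2,2-dimethyl-4H-1,3-benzodioxine; 7 2-(benzyloxy)-5-bromobenzaldehyde
Product: 9 racemic [2-(benzyloxy)-5-bromophenyl](2,2-dimethyl-4H-1,3-benzodioxin-6-yl)methanol, via aryllithium 8 (not isolated)
Conditions: n-BuLi (1.05 equiv), THF, −78 °C; then 7, −78 → −40 °C; H2O
Reagents that add atoms: none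
Why: Bromine–lithium exchange then 1,2-addition of the aryllithium to the aldehyde, which at −78 °C is much faster than exchange with the aryl bromide of 7; the carbinol centre forms as a racemate and is deleted in step 5.

Step 4
Reactants: 9 racemic [2-(benzyloxy)-5-bromophenyl](2,2-dimethyl-4H-1,3-benzodioxin-6-yl)methanol; 10 2-(benzyloxy)benzaldehyde
Product: 12 [2-(benzyloxy)-5-{[2-(benzyloxy)phenyl](hydroxy)methyl}phenyl](2,2-dimethyl-4H-1,3-benzodioxin-6-yl)methanol as a mixture of diastereomers, via dilithio alkoxide 11 (not isolated)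
Conditions: n-BuLi (2.2 equiv), THF, −78 °C; then 10, −78 → 0 °C; H2O
Reagents that add atoms: none
Why: Deprotonation of the carbinol followed by bromine–lithium exchange gives an alkoxide-aryllithium that adds 1,2 to aldehyde 10; the second carbinol centre forms without control, which is irrelevant because both centres are removed in step 5.

Step 5
Reactants: 12 [2-(benzyloxy)-5-{[2-(benzyloxy)phenyl](hydroxy)methyl}phenyl](2,2-dimethyl-4H-1,3-benzodioxin-6-yl)methanol
Product: 14 2-[(2,2-dimethyl-4H-1,3-benzodioxin-6-yl)methyl]-4-(2-hydroxybenzyl)phenol, via bisphenol diol 13 (not isolated)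
Conditions: H2 (3 atm), Pd(OH)2/C, EtOAc, rt
Reagents that add atoms: none
Why: Heterogeneous hydrogenolysis should cleave the two aryl benzyl ethers first and then the two doubly benzylic C–OH bonds, each activated by an ortho or para oxygen on its flanking rings, while the cyclic ketal should survive in a neutral aprotic solvent; both carbinol stereocentres vanish.

Step 6
Reactants: 14 2-[(2,2-dimethyl-4H-1,3-benzodioxin-6-yl)methyl]-4-(2-hydroxybenzyl)phenol
Product: 15 4-(2-acetoxybenzyl)-2-[(2,2-dimethyl-4H-1,3-benzodioxin-6-yl)methyl]phenyl acetate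
Conditions: Ac2O, pyridine, DMAP (cat.), CH2Cl2, 0 °C → rt
Reagents that add atoms: acetic anhydride, CC(=O)OC(C)=O
Why: DMAP-catalysed O-acylation of the two free phenols under basic conditions to which the ketal is inert.

Step 7
Reactants: 15 4-(2-acetoxybenzyl)-2-[(2,2-dimethyl-4H-1,3-benzodioxin-6-yl)methyl]phenyl acetate
Product: 16 4-(2-acetoxybenzyl)-2-[4-hydroxy-3-(hydroxymethyl)benzyl]phenyl acetate
Conditions: AcOH–H2O–THF (3:1:1), 45 °C
Reagents that add atoms: none
Why: Mild acid-catalysed ketal hydrolysis frees the ring E salicyl alcohol while aryl acetates hydrolyse far more slowly in aqueous acetic acid, and a little acetate loss would be harmless since all phenols are unmasked in step 9.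

Step 8
Reactants: 4 (S)-6-(2-hydroxybenzyl)pinocembrin; 16 4-(2-acetoxybenzyl)-2-[4-hydroxy-3-(hydroxymethyl)benzyl]phenyl acetate
Product: 18 (S)-8-{5-[2-acetoxy-5-(2-acetoxybenzyl)benzyl]-2-hydroxybenzyl}-6-(2-hydroxybenzyl)pinocembrin, via ring E ortho-quinone methide 17 (not isolated)
Conditions: 4 (1.5 equiv), ZnCl2 (anhydrous, 3 equiv), 1,4-dioxane, 70 °C, syringe-pump addition of 16
Reagents that add atoms: none
Why: ZnCl2 binds the phenol and benzylic hydroxyl of 16 and assists loss of water to the ring E ortho-quinone methide 17 (or its zinc phenoxide benzyl cation equivalent); C8 of ring A adds to the exocyclic methylene in a conjugate sense and tautomerisation restores both aromatic rings, a Friedel–Crafts hydroxybenzylation. The closest known reaction is the ZnCl2-mediated C-(2-hydroxybenzyl)ation of 5,7-dihydroxyflavanones with salicyl alcohols, the chemistry of step 1. No ring is closed and no stereocentre is formed; C2 is a spectator because the medium contains no base. The step needs site selectivity: ring A has a single free position, C8, activated by O1, the C7 hydroxyl and the para C5 hydroxyl, so it should outrun the monophenol carbons of ring D and ring E, while rings F and G are deactivated as acetates. Slow addition of 16 to an excess of 4 keeps 17 dilute and so suppresses self-condensation at the free ortho carbon of ring E. Acetyl migration between phenols, should it occur, has no consequence because every acetate is removed in step 9.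

Step 9
Reactants: 18 (S)-8-{5-[2-acetoxy-5-(2-acetoxybenzyl)benzyl]-2-hydroxybenzyl}-6-(2-hydroxybenzyl)pinocembrin
Product: 19 sarmentosumin A
Conditions: HCl (0.5 M) in MeOH, rt
Reagents that add atoms: none
Why: Acid-catalysed transesterification of the two aryl acetates with methanol in a base-free medium, which avoids retro-oxa-Michael opening of the flavanone so that C2 should keep its S configuration.

**Compound list**

1 | (S)-pinocembrin, (2S)-5,7-dihydroxyflavanone | O=C1C[C@@H](c2ccccc2)Oc2cc(O)cc(O)c21 | starting material
2 | 2-hydroxybenzyl alcohol | OCc1ccccc1O | starting material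
3 | ortho-quinone methide, 6-methylidenecyclohexa-2,4-dien-1-one | C=C1C=CC=CC1=O | intermediate
4 | (S)-6-(2-hydroxybenzyl)pinocembrin | O=C1C[C@@H](c2ccccc2)Oc2cc(O)c(Cc3ccccc3O)c(O)c21 | intermediate
5 | 5-bromo-2-hydroxybenzyl alcohol | OCc1cc(Br)ccc1O | starting material
6 | 6-bromo-2,2-dimethyl-4H-1,3-benzodioxine | CC1(C)OCc2cc(Br)ccc2O1 | intermediate
7 | 2-(benzyloxy)-5-bromobenzaldehyde | O=Cc1cc(Br)ccc1OCc1ccccc1 | starting material
8 | (2,2-dimethyl-4H-1,3-benzodioxin-6-yl)lithium | CC1(C)OCc2cc([Li])ccc2O1 | intermediate
9 | racemic [2-(benzyloxy)-5-bromophenyl](2,2-dimethyl-4H-1,3-benzodioxin-6-yl)methanol | OC(c1ccc2OC(C)(C)OCc2c1)c1cc(Br)ccc1OCc1ccccc1 | intermediate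
10 | 2-(benzyloxy)benzaldehyde | O=Cc1ccccc1OCc1ccccc1 | starting material
11 | dilithio alkoxide of 9 (lithium alkoxide, lithium in place of bromine) | [Li]OC(c1ccc2OC(C)(C)OCc2c1)c1cc([Li])ccc1OCc1ccccc1 | intermediate
12 | [2-(benzyloxy)-5-{[2-(benzyloxy)phenyl](hydroxy)methyl}phenyl](2,2-dimethyl-4H-1,3-benzodioxin-6-yl)methanol, mixture of diastereomers | OC(c1ccc2OC(C)(C)OCc2c1)c1cc(C(O)c2ccccc2OCc2ccccc2)ccc1OCc1ccccc1 | intermediate
13 | 2-[(2,2-dimethyl-4H-1,3-benzodioxin-6-yl)(hydroxy)methyl]-4-[hydroxy(2-hydroxyphenyl)methyl]phenol, mixture of diastereomers | OC(c1ccc2OC(C)(C)OCc2c1)c1cc(C(O)c2ccccc2O)ccc1O | intermediate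
14 | 2-[(2,2-dimethyl-4H-1,3-benzodioxin-6-yl)methyl]-4-(2-hydroxybenzyl)phenol | CC1(C)OCc2cc(Cc3cc(Cc4ccccc4O)ccc3O)ccc2O1 | intermediate
15 | 4-(2-acetoxybenzyl)-2-[(2,2-dimethyl-4H-1,3-benzodioxin-6-yl)methyl]phenyl acetate | CC1(C)OCc2cc(Cc3cc(Cc4ccccc4OC(C)=O)ccc3OC(C)=O)ccc2O1 | intermediate
16 | 4-(2-acetoxybenzyl)-2-[4-hydroxy-3-(hydroxymethyl)benzyl]phenyl acetate (trimer salicyl alcohol, rings F and G acetylated) | OCc1cc(Cc2cc(Cc3ccccc3OC(C)=O)ccc2OC(C)=O)ccc1O | intermediate
17 | ring E ortho-quinone methide of 16, a 6-methylidenecyclohexa-2,4-dien-1-one carrying the F–G diacetate arm at C4 | C=C1C=C(Cc2cc(Cc3ccccc3OC(C)=O)ccc2OC(C)=O)C=CC1=O | intermediate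
18 | (S)-8-{5-[2-acetoxy-5-(2-acetoxybenzyl)benzyl]-2-hydroxybenzyl}-6-(2-hydroxybenzyl)pinocembrin (target diacetate on rings F and G) | O=C1C[C@@H](c2ccccc2)Oc2c(Cc3cc(Cc4cc(Cc5ccccc5OC(C)=O)ccc4OC(C)=O)ccc3O)c(O)c(Cc3ccccc3O)c(O)c21 | intermediate
19 | sarmentosumin A | O=C1C[C@@H](c2ccccc2)Oc2c(Cc3cc(Cc4cc(Cc5ccccc5O)ccc4O)ccc3O)c(O)c(Cc3ccccc3O)c(O)c21 | target

**Count and risks**

Total steps: 9. Longest linear sequence: 8 steps (5 → 19 through steps 2 to 9).

Steps most likely to fail:

1. Step 8. The quinone methide may be consumed by self-condensation at the free ortho carbon of ring E of a second molecule, or by attack of ring D, faster than the hindered C8 reacts. Prolonged heating with ZnCl2 may also open the pyranone ring and erode the C2 configuration. The fallback sets out from 16 and replaces the quinone methide by an aldehyde electrophile. Oxidation of the benzylic alcohol with activated MnO2 in CH2Cl2 should give the salicylaldehyde 4-(2-acetoxybenzyl)-2-(3-formyl-4-hydroxybenzyl)phenyl acetate F1. F1 is then condensed with 4 in TFA–CH2Cl2 at 0 °C in the presence of Et3SiH, a reductive Friedel–Crafts alkylation. The carbinol formed at C8 ionises to a cation stabilised by both flanking oxygenated rings and is reduced by the silane, so the aldehyde cannot oligomerise through a quinone methide. The sequence comes back to the route at 18.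

2. Step 1. Hydroxybenzylation may favour C8 or run on to the 6,8-bis adduct, and the two mono isomers may co-elute, so that little pure C6 isomer is obtained. The fallback sets out from 1 and fixes the position by halogenation and cross-coupling.
   - Mitsunobu benzylation of the more acidic C7 hydroxyl (BnOH, PPh3, DIAD, THF) should give (S)-7-(benzyloxy)-5-hydroxyflavanone F2.
   - Iodination ortho to the chelated C5 hydroxyl with benzyltrimethylammonium dichloroiodate and CaCO3 in CH2Cl2–MeOH should give (S)-7-(benzyloxy)-5-hydroxy-6-iodoflavanone F3.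
   - Base-free Negishi coupling with 2-(benzyloxy)benzylzinc chloride (Pd(OAc)2, SPhos, THF, rt) should give (S)-7-(benzyloxy)-6-[2-(benzyloxy)benzyl]-5-hydroxyflavanone F4.
   - Brief hydrogenolysis (H2, Pd/C, EtOAc) removes both benzyl ethers and comes back to the route at 4.

3. Step 5. Reduction of the two diaryl carbinol C–O bonds may be sluggish under neutral conditions, whereas forcing or acidic conditions may open the benzodioxine by hydrogenolysis of its benzylic C–O bond or by loss of the ketal. The fallback sets out from 12 and separates the two events. Hydrogenolysis at 1 atm over Pd/C in EtOAc is stopped after O-debenzylation and the bisphenol diol 13 is isolated. 13 is then deoxygenated with NaBH4 in aqueous NaOH–EtOH at 70 °C: each phenoxide expels hydroxide to a quinone methide that takes up hydride, and the ketal is stable to base. This comes back to the route at 14 and passes through no compound outside the list (F0).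

**Further compounds**

F1 | step 8 | 4-(2-acetoxybenzyl)-2-(3-formyl-4-hydroxybenzyl)phenyl acetate | O=Cc1cc(Cc2cc(Cc3ccccc3OC(C)=O)ccc2OC(C)=O)ccc1O
F2 | step 1 | (S)-7-(benzyloxy)-5-hydroxyflavanone | O=C1C[C@@H](c2ccccc2)Oc2cc(OCc3ccccc3)cc(O)c21
F3 | step 1 | (S)-7-(benzyloxy)-5-hydroxy-6-iodoflavanone | O=C1C[C@@H](c2ccccc2)Oc2cc(OCc3ccccc3)c(I)c(O)c21
F4 | step 1 | (S)-7-(benzyloxy)-6-[2-(benzyloxy)benzyl]-5-hydroxyflavanone | O=C1C[C@@H](c2ccccc2)Oc2cc(OCc3ccccc3)c(Cc3ccccc3OCc3ccccc3)c(O)c21
F0 | step 5 | none | none
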